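## Retrosynthetic overview

1. Target diacetate ⇒ (E)-2-alkylbut-2-ene-1,4-diol ⇒ alkoxide-directed anti-carbomagnesiation of but-2-yne-1,4-diol by a homoallylic Grignard reagent (forms the chain–butenediol bond and the E-butenediol).
2. Homoallylic bromide ⇒ (E)-homoallylic alcohol ⇒ terminal alkyne + Me3Al + oxirane (Zr-catalysed carboalumination sets the E-trisubstituted alkene).
3. Terminal alkyne ⇒ aldehyde ⇒ dioxolane ⇒ enol triflate (Pd/formate reduction fixes the endocyclic 2-ene).
4. Enol triflate ⇒ 2,4,4-trimethylcyclohex-2-enone + acetal Grignard reagent by the proposed Cu-catalysed enantioselective conjugate addition/O-triflation (ring–chain bond and the only stereocentre).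
5. Ring order: the single carbocycle is bought intact in the enone; no ring is formed in the route.

Assumption: 2,4,4-trimethylcyclohex-2-en-1-one, 2-(2-bromoethyl)-1,3-dioxolane and but-2-yne-1,4-diol are taken as catalogue chemicals, and the proposed catalyst is used as the enantiomer that delivers the drawn configuration.

## Route

Step 1
Reactants: 1 2,4,4-trimethylcyclohex-2-en-1-one; 2 2-(2-bromoethyl)-1,3-dioxolane
Product: 5 (3S)-3-[2-(1,3-dioxolan-2-yl)ethyl]-2,4,4-trimethylcyclohex-1-en-1-yl trifluoromethanesulfonate, via Grignard reagent 3 (not isolated), via magnesium enolate 4 (not isolated)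
Conditions: 2, Mg, 2-MeTHF, 25 °C; then 1, CuCl (5 mol %), Taniaphos (6 mol %, using the enantiomer that gives the (3S)-enolate), Et2O/2-MeTHF, −40 °C, slow addition of 3; then Comins' reagent, THF, −40 → 0 °C; aq. NH4Cl
Reagents that add atoms: Comins' reagent, N-(5-chloropyridin-2-yl)-1,1,1-trifluoro-N-[(trifluoromethyl)sulfonyl]methanesulfonamide, FC(F)(F)S(=O)(=O)N(c1ccc(Cl)cn1)S(=O)(=O)C(F)(F)F
Why: Proposed new method: a Cu(I)/ferrocenyl-diphosphine-catalysed enantioselective conjugate addition of a functionalised primary alkyl Grignard reagent to an α-methyl-γ,γ-dimethyl cyclohexenone, a doubly flanked β-carbon on which this reactivity has not been shown, coupled with in-flask O-triflation; the chiral alkylcuprate π-complexes one enantioface of C2=C3, oxidative addition gives a Cu(III) β-cuprio enolate held by Mg–O coordination, and reductive elimination forms the C3–C bond, sets C3 as S under ligand control and leaves the regiodefined C1=C2 magnesium enolate that Comins' reagent triflates on oxygen; the closest known reaction type is the Cu-catalysed asymmetric conjugate addition of Grignard reagents to cyclohex-2-enone (and of zinc or aluminium alkyls to 4,4-dimethyl- or 2-methylcyclohexenone separately) followed by enolate triflation.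

Step 2
Reactants: 5 (3S)-3-[2-(1,3-dioxolan-2-yl)ethyl]-2,4,4-trimethylcyclohex-1-en-1-yl trifluoromethanesulfonate
Product: 6 2-{2-[(1S)-2,6,6-trimethylcyclohex-2-en-1-yl]ethyl}-1,3-dioxolane
Conditions: Pd(OAc)2 (5 mol %), PPh3 (10 mol %), HCO2H, n-Bu3N, DMF, 60 °C
Reagents that add atoms: none
Why: Pd-catalysed formate reduction of an enol triflate (oxidative addition, formate exchange, decarboxylation, C–H reductive elimination) replaces OTf by H without moving the C=C bond, so the endocyclic 2-ene is obtained regiospecifically and the adjacent stereocentre is untouched.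

Step 3
Reactants: 6 2-{2-[(1S)-2,6,6-trimethylcyclohex-2-en-1-yl]ethyl}-1,3-dioxolane
Product: 7 3-[(1S)-2,6,6-trimethylcyclohex-2-en-1-yl]propanal
Conditions: 1 M aq. HCl, THF, 23 °C
Reagents that add atoms: water O
Why: Acid-catalysed acetal hydrolysis of the dioxolane proceeds under dilute acid at room temperature, conditions under which the trisubstituted ring alkene neither migrates nor adds to the aldehyde.

Step 4
Reactants: 7 3-[(1S)-2,6,6-trimethylcyclohex-2-en-1-yl]propanal
Product: 8 (6S)-6-(but-3-yn-1-yl)-1,5,5-trimethylcyclohex-1-ene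
Conditions: dimethyl (1-diazo-2-oxopropyl)phosphonate, K2CO3, MeOH, 0 → 23 °C
Reagents that add atoms: dimethyl (1-diazo-2-oxopropyl)phosphonate CC(=O)C(=[N+]=[N-])P(=O)(OC)OC
Why: Seyferth–Gilbert homologation in the Ohira–Bestmann variant converts the aldehyde into the terminal alkyne under mild base, and the stereocentre is γ to the carbonyl and cannot epimerise.

Step 5
Reactants: 8 (6S)-6-(but-3-yn-1-yl)-1,5,5-trimethylcyclohex-1-ene
Product: 11 (3E)-4-methyl-6-[(1S)-2,6,6-trimethylcyclohex-2-en-1-yl]hex-3-en-1-ol, via alkenylalane 9 (not isolated), via lithium alkenylaluminate 10 (not isolated)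
Conditions: Me3Al, Cp2ZrCl2 (25 mol %), CH2Cl2, 0 → 23 °C; volatiles removed; n-BuLi, hexane, 0 °C; oxirane, THF, 0 → 23 °C; aq. Rochelle salt
Reagents that add atoms: trimethylaluminium C[Al](C)C; oxirane C1CO1
Why: Negishi Zr-catalysed syn-carboalumination of the terminal alkyne places Me on the internal carbon and Al on the terminus cis to it, and the derived aluminate opens oxirane with retention at the alkenyl carbon, so the trisubstituted alkene is formed as the E isomer only while the ring alkene is inert.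

Step 6
Reactants: 11 (3E)-4-methyl-6-[(1S)-2,6,6-trimethylcyclohex-2-en-1-yl]hex-3-en-1-ol
Product: 12 (6S)-6-[(3E)-6-bromo-3-methylhex-3-en-1-yl]-1,5,5-trimethylcyclohex-1-ene
Conditions: CBr4, PPh3, CH2Cl2, 0 °C
Reagents that add atoms: tetrabromomethane BrC(Br)(Br)Br
Why: The Appel reaction converts the primary alcohol into the bromide by SN2 displacement of an alkoxyphosphonium ion under neutral conditions that leave both alkenes unchanged.

Step 7
Reactants: 12 (6S)-6-[(3E)-6-bromo-3-methylhex-3-en-1-yl]-1,5,5-trimethylcyclohex-1-ene; 13 but-2-yne-1,4-diol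
Product: 17 (2E)-2-{(3E)-4-methyl-6-[(1S)-2,6,6-trimethylcyclohex-2-en-1-yl]hex-3-en-1-yl}but-2-ene-1,4-diol, via Grignard reagent 14 (not isolated), via magnesium dialkoxide 15 (not isolated), via alkenylmagnesium adduct 16 (not isolated)
Conditions: 12, Mg, THF, 45 °C; separately 13 (2 equiv), MeMgCl (4 equiv), THF, 0 °C; combine, CuI (10 mol %), THF, 65 °C; aq. NH4Cl
Reagents that add atoms: none
Why: Alkoxide-directed Cu-catalysed anti-carbomagnesiation of a propargylic alcohol puts the alkyl group on the carbon next to the directing CH2O–Mg and the magnesium trans to it in a five-membered O–Mg–C chelate, so protonolysis gives the E-diol (the two CH2OH groups trans, the chain cis to the C1 CH2OH) from the symmetric alkyne without a regiochemical issue.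

Step 8
Reactants: 17 (2E)-2-{(3E)-4-methyl-6-[(1S)-2,6,6-trimethylcyclohex-2-en-1-yl]hex-3-en-1-yl}but-2-ene-1,4-diol
Product: 18 (2E)-2-{(3E)-4-methyl-6-[(1S)-2,6,6-trimethylcyclohex-2-en-1-yl]hex-3-en-1-yl}but-2-ene-1,4-diyl diacetate (CNP0186001.1)
Conditions: Ac2O, pyridine, DMAP (5 mol %), CH2Cl2, 0 → 23 °C
Reagents that add atoms: acetic anhydride CC(=O)OC(C)=O
Why: DMAP-catalysed acylation of the two primary allylic alcohols gives the diacetate without touching the alkene geometries or the stereocentre.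

## Compound list

1 | 2,4,4-trimethylcyclohex-2-en-1-one | CC1=CC(C)(C)CCC1=O | starting material
2 | 2-(2-bromoethyl)-1,3-dioxolane | BrCCC1OCCO1 | starting material
3 | [2-(1,3-dioxolan-2-yl)ethyl]magnesium bromide | Br[Mg]CCC1OCCO1 | intermediate
4 | bromomagnesium (3S)-3-[2-(1,3-dioxolan-2-yl)ethyl]-2,4,4-trimethylcyclohex-1-en-1-olate | O1CCOC1CC[C@@H]1C(C)=C(O[Mg]Br)CCC1(C)C | intermediate
5 | (3S)-3-[2-(1,3-dioxolan-2-yl)ethyl]-2,4,4-trimethylcyclohex-1-en-1-yl trifluoromethanesulfonate | O1CCOC1CC[C@@H]1C(C)=C(OS(=O)(=O)C(F)(F)F)CCC1(C)C | intermediate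
6 | 2-{2-[(1S)-2,6,6-trimethylcyclohex-2-en-1-yl]ethyl}-1,3-dioxolane | O1CCOC1CC[C@@H]1C(C)=CCCC1(C)C | intermediate
7 | 3-[(1S)-2,6,6-trimethylcyclohex-2-en-1-yl]propanal | O=CCC[C@@H]1C(C)=CCCC1(C)C | intermediate
8 | (6S)-6-(but-3-yn-1-yl)-1,5,5-trimethylcyclohex-1-ene | C#CCC[C@@H]1C(C)=CCCC1(C)C | intermediate
9 | dimethyl{(1E)-2-methyl-4-[(1S)-2,6,6-trimethylcyclohex-2-en-1-yl]but-1-en-1-yl}alumane | C[Al](C)/C=C(\C)CC[C@@H]1C(C)=CCCC1(C)C | intermediate
10 | lithium butyl(dimethyl){(1E)-2-methyl-4-[(1S)-2,6,6-trimethylcyclohex-2-en-1-yl]but-1-en-1-yl}aluminate | [Li+].CCCC[Al-](C)(C)/C=C(\C)CC[C@@H]1C(C)=CCCC1(C)C | intermediate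
11 | (3E)-4-methyl-6-[(1S)-2,6,6-trimethylcyclohex-2-en-1-yl]hex-3-en-1-ol | OCC/C=C(\C)CC[C@@H]1C(C)=CCCC1(C)C | intermediate
12 | (6S)-6-[(3E)-6-bromo-3-methylhex-3-en-1-yl]-1,5,5-trimethylcyclohex-1-ene | BrCC/C=C(\C)CC[C@@H]1C(C)=CCCC1(C)C | intermediate
13 | but-2-yne-1,4-diol | OCC#CCO | starting material
14 | {(3E)-4-methyl-6-[(1S)-2,6,6-trimethylcyclohex-2-en-1-yl]hex-3-en-1-yl}magnesium bromide | Br[Mg]CC/C=C(\C)CC[C@@H]1C(C)=CCCC1(C)C | intermediate
15 | bis(chloromagnesium) but-2-yne-1,4-diolate | Cl[Mg]OCC#CCO[Mg]Cl | intermediate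
16 | {(2Z)-1,4-bis[(chloromagnesio)oxy]-3-{(3E)-4-methyl-6-[(1S)-2,6,6-trimethylcyclohex-2-en-1-yl]hex-3-en-1-yl}but-2-en-2-yl}magnesium bromide (Mg trans to the new alkyl group) | Cl[Mg]OC/C([Mg]Br)=C(\CC/C=C(\C)CC[C@@H]1C(C)=CCCC1(C)C)CO[Mg]Cl | intermediate
17 | (2E)-2-{(3E)-4-methyl-6-[(1S)-2,6,6-trimethylcyclohex-2-en-1-yl]hex-3-en-1-yl}but-2-ene-1,4-diol | OC/C=C(\CC/C=C(\C)CC[C@@H]1C(C)=CCCC1(C)C)CO | intermediate
18 | (2E)-2-{(3E)-4-methyl-6-[(1S)-2,6,6-trimethylcyclohex-2-en-1-yl]hex-3-en-1-yl}but-2-ene-1,4-diyl diacetate | CC(=O)OC/C=C(\CC/C=C(\C)CC[C@@H]1C(C)=CCCC1(C)C)COC(C)=O | target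

## Step count and risk

Total step count: 8. Longest linear sequence: 8 steps (1 → 18; 2 and 13 enter as purchased reagents).

The three steps most likely to fail:

Step 1 (the proposed new method). The β-carbon is flanked by the α-methyl group and the quaternary carbon, so slow addition, competing 1,2-addition or modest enantioselectivity are possible. The fallback uses known chemistry only, sets out from 1 and comes back to the route at 8, replacing steps 1 to 4. Enone 1 is reduced with (S)-Me-CBS and BH3·SMe2 (the substituted vinyl side acting as the large group) to (1R)-2,4,4-trimethylcyclohex-2-en-1-ol F1. Johnson–Claisen rearrangement of this alcohol with triethyl orthoacetate and catalytic propionic acid at 140 °C transfers the C–O chirality suprafacially to the carbon next to the gem-dimethyl group and gives ethyl 2-[(1S)-2,6,6-trimethylcyclohex-2-en-1-yl]acetate F2, with the ring alkene already in the 2-position. LiAlH4 in THF reduces the ester to 2-[(1S)-2,6,6-trimethylcyclohex-2-en-1-yl]ethan-1-ol F3. I2, PPh3 and imidazole give (6S)-6-(2-iodoethyl)-1,5,5-trimethylcyclohex-1-ene F4, and displacement with lithium acetylide–ethylenediamine complex in DMSO gives alkyne 8.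

Step 5. The carboalumination is dependable, but ate-complex formation and epoxide opening in the same flask can give low yields with residual aluminium and zirconium species present. The fallback sets out from 8 and comes back at 11. The same carboalumination is quenched with I2 to give (6S)-6-[(3E)-4-iodo-3-methylbut-3-en-1-yl]-1,5,5-trimethylcyclohex-1-ene F5. Suzuki–Miyaura coupling with vinylboronic acid pinacol ester (PdCl2(dppf), aq. K3PO4, THF) gives (6S)-1,5,5-trimethyl-6-[(3E)-3-methylhexa-3,5-dien-1-yl]cyclohex-1-ene F6. Hydroboration of the terminal vinyl group with 9-BBN, which is selective over both trisubstituted alkenes, followed by NaOH/H2O2 gives alcohol 11.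

Step 7. A primary alkyl Grignard reagent adds more slowly than allyl or aryl reagents, and the magnesium dialkoxide is poorly soluble. The fallback sets out from 12 and 13 and comes back at 17. Diol 13 is converted by Red-Al trans-hydroalumination and iodination into (2Z)-2-iodobut-2-ene-1,4-diol F7, which is silylated (TBSCl, imidazole, DMF) to (2Z)-1,4-bis[(tert-butyldimethylsilyl)oxy]-2-iodobut-2-ene F8. Bromide 12 is converted with activated Zn dust and LiCl in THF at 50 °C into {(3E)-4-methyl-6-[(1S)-2,6,6-trimethylcyclohex-2-en-1-yl]hex-3-en-1-yl}zinc bromide F9. Negishi coupling of the two (Pd(OAc)2, SPhos, THF, 40 °C) proceeds with retention at the alkenyl carbon and gives (2E)-1,4-bis[(tert-butyldimethylsilyl)oxy]-2-{(3E)-4-methyl-6-[(1S)-2,6,6-trimethylcyclohex-2-en-1-yl]hex-3-en-1-yl}but-2-ene F10. TBAF in THF then gives diol 17.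

## Further compounds

F1 | step 1 | (1R)-2,4,4-trimethylcyclohex-2-en-1-ol | O[C@@H]1CCC(C)(C)C=C1C
F2 | step 1 | ethyl 2-[(1S)-2,6,6-trimethylcyclohex-2-en-1-yl]acetate | CCOC(=O)C[C@@H]1C(C)=CCCC1(C)C
F3 | step 1 | 2-[(1S)-2,6,6-trimethylcyclohex-2-en-1-yl]ethan-1-ol | OCC[C@@H]1C(C)=CCCC1(C)C
F4 | step 1 | (6S)-6-(2-iodoethyl)-1,5,5-trimethylcyclohex-1-ene | ICC[C@@H]1C(C)=CCCC1(C)C
F5 | step 5 | (6S)-6-[(3E)-4-iodo-3-methylbut-3-en-1-yl]-1,5,5-trimethylcyclohex-1-ene | I/C=C(\C)CC[C@@H]1C(C)=CCCC1(C)C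
F6 | step 5 | (6S)-1,5,5-trimethyl-6-[(3E)-3-methylhexa-3,5-dien-1-yl]cyclohex-1-ene | C=C/C=C(\C)CC[C@@H]1C(C)=CCCC1(C)C
F7 | step 7 | (2Z)-2-iodobut-2-ene-1,4-diol | OC/C=C(\I)CO
F8 | step 7 | (2Z)-1,4-bis[(tert-butyldimethylsilyl)oxy]-2-iodobut-2-ene | CC(C)(C)[Si](C)(C)OC/C=C(\I)CO[Si](C)(C)C(C)(C)C
F9 | step 7 | {(3E)-4-methyl-6-[(1S)-2,6,6-trimethylcyclohex-2-en-1-yl]hex-3-en-1-yl}zinc bromide | Br[Zn]CC/C=C(\C)CC[C@@H]1C(C)=CCCC1(C)C
F10 | step 7 | (2E)-1,4-bis[(tert-butyldimethylsilyl)oxy]-2-{(3E)-4-methyl-6-[(1S)-2,6,6-trimethylcyclohex-2-en-1-yl]hex-3-en-1-yl}but-2-ene | CC(C)(C)[Si](C)(C)OC/C=C(\CC/C=C(\C)CC[C@@H]1C(C)=CCCC1(C)C)CO[Si](C)(C)C(C)(C)C
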